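**Retrosynthetic overview**
1. Target ⇒ diol 25 + 2 senecioyl chloride (double acylation). The isopropenyl group comes from the C7 enolate of a cis-decalone plus acetone (aldol, then dehydration), and the 9-OH from Rubottom oxidation of the Δ8(9) silyl enol ether.
2. cis-Decalone 14 ⇒ Δ9-8-octalone 13 (hydrogenation). 3α-OH and 4β-CH3 ⇒ hydroboration of a Δ3 olefin, made from the C4 ketone via enol triflate and methyl cuprate, with the enone masked as a dithiolane.
3. (S)-Wieland–Miescher ketone ⇒ 2-methylcyclohexane-1,3-dione + methyl vinyl ketone: an intermolecular Michael addition joins the two fragments (C5–C6, quaternary C5), then a proline-catalysed aldol condensation follows.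
4. Ring order: ring A is the purchased cyclohexanedione; ring B is closed second (Michael, then intramolecular aldol).

Convention: eremophilane numbering (ring A = C1–C5, C10; ring B = C5–C10; CH3 on C4 and C5); β = face of the C5 methyl; target = (3R,4R,5R,7R,9R,10S), i.e. 3α,9β-diacyloxy, 7β-isopropenyl, 10β-H (cis-fused).

**Step 1**
Reactants: 1 2-methylcyclohexane-1,3-dione; 2 but-3-en-2-one (methyl vinyl ketone)
Product: 3 2-methyl-2-(3-oxobutyl)cyclohexane-1,3-dione
Conditions: H2O, AcOH (cat.), hydroquinone (cat.), 75 °C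
Reagents that add atoms: none
Why: Intermolecular Michael addition of the acidic 1,3-dione to the enone joins the two fragments and creates the quaternary carbon (future C5); no stereocentre yet because the triketone is achiral.

**Step 2**
Reactants: 3 2-methyl-2-(3-oxobutyl)cyclohexane-1,3-dione
Product: 5 (S)-Wieland–Miescher ketone [(8aS)-8a-methyl-3,4,8,8a-tetrahydronaphthalene-1,6(2H,7H)-dione], via cis-ketol 4 (not isolated)
Conditions: (S)-proline (5 mol%), DMSO, rt, 5 d; recrystallise (Et2O–hexane) to ≥99% ee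
Reagents that add atoms: none
Why: Hajos–Parrish–Eder–Sauer–Wiechert enamine aldol condensation; (S)-proline selects one of the two enantiotopic ring carbonyls and so sets C5 as the (S)-enone.

**Step 3**
Reactants: 5 (S)-Wieland–Miescher ketone
Product: 6 (S)-Wieland–Miescher ketone 6-(1,3-dithiolane) [spiro-dithiolane at the enone carbon C8; Δ9(10); C4 ketone free]
Conditions: HS(CH2)2SH (1.05 equiv), p-TsOH (cat.), AcOH, rt
Reagents that add atoms: ethane-1,2-dithiol, SCCS
Why: Acid-catalysed thioketalisation is selective for the unhindered conjugated carbonyl over the neopentyl C4 ketone, and the double bond stays at Δ9(10).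

**Step 4**
Reactants: 6 (S)-Wieland–Miescher ketone 6-(1,3-dithiolane)
Product: 8 Δ3-enol triflate of 6 (C4–OTf; C3=C4 and C9=C10; C8 dithiolane), via potassium Δ3-enolate 7 (not isolated)
Conditions: KHMDS, THF, −78 °C; PhNTf2, −78 → 0 °C; aq. NH4Cl
Reagents that add atoms: N-phenylbis(trifluoromethanesulfonimide), O=S(=O)(N(c1ccccc1)S(=O)(=O)C(F)(F)F)C(F)(F)F
Why: Enol triflate formation; the only ketone can enolise only toward C3 because C5 is quaternary.

**Step 5**
Reactants: 8 Δ3-enol triflate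
Product: 9 8,8-ethylenedithio-11,12,13-trinoreremophila-3,9-diene (4-CH3 on the Δ3 olefin; 5β-CH3)
Conditions: Me2CuLi (from MeLi + CuI, 3 equiv), THF, −15 → 0 °C
Reagents that add atoms: lithium dimethylcuprate, [Li+].C[Cu-]C
Why: Cuprate cross-coupling of an alkenyl triflate (McMurry–Scott) replaces OTf by CH3 without moving the double bond.

**Step 6**
Reactants: 9 8,8-ethylenedithio-11,12,13-trinoreremophila-3,9-diene
Product: 11 8,8-ethylenedithio-11,12,13-trinoreremophil-9-en-3α-ol (4β-CH3; 5β-CH3), via C3α-alkylborane 10 (not isolated)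
Conditions: BH3·SMe2 (1.2 equiv), THF, 0 °C → rt; then 3 M NaOH, 30% H2O2, 0 °C
Reagents that add atoms: hydrogen peroxide, OO
Why: Hydroboration–oxidation adds H and B syn and anti-Markovnikov to the Δ3 olefin from the α face, opposite the axial C5 methyl, which sets C3 (α-OH) and C4 (α-H, β-CH3) together; the Δ9 olefin, flanked by the dithiolane and C5, is too hindered to compete.

**Step 7**
Reactants: 11 8,8-ethylenedithio-11,12,13-trinoreremophil-9-en-3α-ol
Product: 12 3α-(tert-butyldimethylsilyloxy)-8,8-ethylenedithio-11,12,13-trinoreremophil-9-ene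
Conditions: TBSCl, imidazole, DMF, rt
Reagents that add atoms: tert-butyldimethylsilyl chloride, CC(C)(C)[Si](C)(C)Cl
Why: Standard silylation of the equatorial secondary alcohol gives an ether that survives all later base, oxidant and hydrogenation steps.

**Step 8**
Reactants: 12 3α-(tert-butyldimethylsilyloxy)-8,8-ethylenedithio-11,12,13-trinoreremophil-9-ene
Product: 13 3α-(tert-butyldimethylsilyloxy)-11,12,13-trinoreremophil-9-en-8-one
Conditions: MeI (excess), CaCO3, MeCN–H2O 4:1, 55 °C
Reagents that add atoms: water, O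
Why: Alkylative dethioketalisation (S-methylation, then hydrolysis of the allylic thioketal) unmasks the enone under neutral conditions that leave the TBS ether untouched.

**Step 9**
Reactants: 13 3α-(tert-butyldimethylsilyloxy)-11,12,13-trinoreremophil-9-en-8-one
Product: 14 3α-(tert-butyldimethylsilyloxy)-11,12,13-trinor-10βH-eremophilan-8-one (cis-fused)
Conditions: H2 (1 atm), 10% Pd/C, EtOH, Et3N (1%), rt
Reagents that add atoms: none
Why: Heterogeneous hydrogenation of a 4β,5β-dimethyl-Δ9-8-octalone in weakly basic medium is expected to place H at C10 cis to the C5 methyl (cis-decalone), as Δ4-3-keto steroids give 5β products.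

**Step 10**
Reactants: 14 3α-(tert-butyldimethylsilyloxy)-11,12,13-trinor-10βH-eremophilan-8-one
Product: 15 3α-(tert-butyldimethylsilyloxy)-8-(trimethylsilyloxy)-11,12,13-trinor-10βH-eremophil-8-ene (Δ8(9) silyl enol ether)
Conditions: TMSCl, Et3N, DMF, 90 °C
Reagents that add atoms: chlorotrimethylsilane, C[Si](C)(C)Cl
Why: Thermodynamic silyl enol ether formation; the cis-fused ketone, held in the steroid-like conformation by the equatorial 3α-OTBS and 4β-CH3, enolises toward C9 as 5β-3-keto steroids enolise toward C4.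

**Step 11**
Reactants: 15 Δ8(9) silyl enol ether
Product: 18 3α-(tert-butyldimethylsilyloxy)-9β-hydroxy-11,12,13-trinor-10βH-eremophilan-8-one, via 8β,9β-epoxy silyl ether 16 (not isolated), via 9β-trimethylsilyloxy ketone 17 (not isolated)
Conditions: mCPBA, NaHCO3, CH2Cl2, −20 → 0 °C; then citric acid, MeOH, rt
Reagents that add atoms: 3-chloroperoxybenzoic acid, O=C(OO)c1cccc(Cl)c1
Why: Rubottom oxidation; the peracid attacks the convex β face (the α face is blocked by the axial C4–C5 bond), giving the equatorial 9β-oxygen, which is also the more stable epimer.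

**Step 12**
Reactants: 18 3α-(tert-butyldimethylsilyloxy)-9β-hydroxy-11,12,13-trinor-10βH-eremophilan-8-one
Product: 19 3α,9β-bis(tert-butyldimethylsilyloxy)-11,12,13-trinor-10βH-eremophilan-8-one
Conditions: TBSOTf, 2,6-lutidine, CH2Cl2, 0 °C
Reagents that add atoms: tert-butyldimethylsilyl trifluoromethanesulfonate, CC(C)(C)[Si](C)(C)OS(=O)(=O)C(F)(F)F
Why: O-Silylation of the acyloin hydroxyl protects it and makes C9–H hindered, so later enolisation goes to C7.

**Step 13**
Reactants: 19 3α,9β-bis(tert-butyldimethylsilyloxy)-11,12,13-trinor-10βH-eremophilan-8-one; 20 acetone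
Product: 22 3α,9β-bis(tert-butyldimethylsilyloxy)-11-hydroxy-10βH-eremophilan-8-one (7β side chain), via lithium Δ7-enolate 21 (not isolated)
Conditions: LDA, THF, −78 °C; acetone (3 equiv), −78 °C; AcOH quench at −78 °C
Reagents that add atoms: none
Why: Directed aldol addition; LDA removes a C7 proton (C9–H is tertiary and flanked by OTBS), and acetone adds on the convex β face to give the equatorial 7β side chain, also the thermodynamic epimer.

**Step 14**
Reactants: 22 3α,9β-bis(tert-butyldimethylsilyloxy)-11-hydroxy-10βH-eremophilan-8-one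
Product: 24 3α,9β-bis(tert-butyldimethylsilyloxy)-10βH-eremophil-11-en-8-one, via C11 chlorosulfite 23 (not isolated)
Conditions: SOCl2, pyridine, CH2Cl2, −20 → 0 °C
Reagents that add atoms: none
Why: Dehydration through the chlorosulfite (E2 with pyridine) should take one of the six methyl hydrogens rather than the hindered C7–H, giving the non-conjugated isopropenyl group and leaving C7 untouched.

**Step 15**
Reactants: 24 3α,9β-bis(tert-butyldimethylsilyloxy)-10βH-eremophil-11-en-8-one
Product: 25 3α,9β-dihydroxy-10βH-eremophil-11-en-8-one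
Conditions: HF·pyridine, pyridine, THF, 0 °C → rt
Reagents that add atoms: none
Why: Fluoride-mediated desilylation under buffered conditions removes both TBS groups without enolising the β,γ-unsaturated ketone.

**Step 16**
Reactants: 25 3α,9β-dihydroxy-10βH-eremophil-11-en-8-one; 26 3-methylbut-2-enoyl chloride (senecioyl chloride)
Product: 28 (3R,4R,5R,7R,9R,10S)-3α,9β-bis(3-methylbut-2-enoyloxy)-10βH-eremophil-11-en-8-one (CNP0264508.1), via 3-monoester 27 (not isolated)
Conditions: 26 (3 equiv), pyridine, DMAP (cat.), CH2Cl2, 0 °C → rt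
Reagents that add atoms: none
Why: DMAP-catalysed acylation of both secondary alcohols; the weak base avoids vinylketene formation from the acid chloride, and C7 and C9 are already in their equatorial configurations.

**Compound list**
1 | 2-methylcyclohexane-1,3-dione | CC1C(=O)CCCC1=O | starting material
2 | but-3-en-2-one (methyl vinyl ketone) | C=CC(C)=O | starting material
3 | 2-methyl-2-(3-oxobutyl)cyclohexane-1,3-dione | CC(=O)CCC1(C)C(=O)CCCC1=O | intermediate
4 | cis-ketol, (4aS,8aS)-4a-hydroxy-8a-methyloctahydronaphthalene-1,6-dione | C1C[C@@]2(C)[C@](O)(CCCC2=O)CC1=O | intermediate (not isolated)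
5 | (S)-Wieland–Miescher ketone | C1C[C@@]2(C)C(CCCC2=O)=CC1=O | intermediate
6 | (S)-Wieland–Miescher ketone 6-(1,3-dithiolane) | C1C[C@@]2(C)C(CCCC2=O)=CC13SCCS3 | intermediate
7 | potassium Δ3-enolate of 6 | C1C[C@@]2(C)C(CCC=C2O[K])=CC13SCCS3 | intermediate (not isolated)
8 | Δ3-enol triflate of 6 | C1C[C@@]2(C)C(CCC=C2OS(=O)(=O)C(F)(F)F)=CC13SCCS3 | intermediate
9 | 8,8-ethylenedithio-11,12,13-trinoreremophila-3,9-diene | C1C[C@@]2(C)C(CCC=C2C)=CC13SCCS3 | intermediate
10 | C3α-alkylborane (drawn as the monoalkylborane) | C1C[C@@]2(C)C(CC[C@@H](B)[C@@H]2C)=CC13SCCS3 | intermediate (not isolated)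
11 | 8,8-ethylenedithio-11,12,13-trinoreremophil-9-en-3α-ol | C1C[C@@]2(C)C(CC[C@@H](O)[C@@H]2C)=CC13SCCS3 | intermediate
12 | 3α-TBSO-8,8-ethylenedithio-11,12,13-trinoreremophil-9-ene | C1C[C@@]2(C)C(CC[C@@H](O[Si](C)(C)C(C)(C)C)[C@@H]2C)=CC13SCCS3 | intermediate
13 | 3α-TBSO-11,12,13-trinoreremophil-9-en-8-one | C1C[C@@]2(C)C(CC[C@@H](O[Si](C)(C)C(C)(C)C)[C@@H]2C)=CC1=O | intermediate
14 | 3α-TBSO-11,12,13-trinor-10βH-eremophilan-8-one | C1C[C@@]2(C)[C@H](CC[C@@H](O[Si](C)(C)C(C)(C)C)[C@@H]2C)CC1=O | intermediate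
15 | Δ8(9) trimethylsilyl enol ether of 14 | C1C[C@@]2(C)[C@H](CC[C@@H](O[Si](C)(C)C(C)(C)C)[C@@H]2C)C=C1O[Si](C)(C)C | intermediate
16 | 8β,9β-epoxy-8α-trimethylsilyloxy derivative | C1C[C@@]2(C)[C@H](CC[C@@H](O[Si](C)(C)C(C)(C)C)[C@@H]2C)[C@@H](O3)[C@]13O[Si](C)(C)C | intermediate (not isolated)
17 | 3α-TBSO-9β-trimethylsilyloxy-11,12,13-trinor-10βH-eremophilan-8-one | C1C[C@@]2(C)[C@H](CC[C@@H](O[Si](C)(C)C(C)(C)C)[C@@H]2C)[C@@H](O[Si](C)(C)C)C1=O | intermediate (not isolated)
18 | 3α-TBSO-9β-hydroxy-11,12,13-trinor-10βH-eremophilan-8-one | C1C[C@@]2(C)[C@H](CC[C@@H](O[Si](C)(C)C(C)(C)C)[C@@H]2C)[C@@H](O)C1=O | intermediate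
19 | 3α,9β-bis(TBSO)-11,12,13-trinor-10βH-eremophilan-8-one | C1C[C@@]2(C)[C@H](CC[C@@H](O[Si](C)(C)C(C)(C)C)[C@@H]2C)[C@@H](O[Si](C)(C)C(C)(C)C)C1=O | intermediate
20 | acetone | CC(C)=O | starting material
21 | lithium Δ7-enolate of 19 | C=1C[C@@]2(C)[C@H](CC[C@@H](O[Si](C)(C)C(C)(C)C)[C@@H]2C)[C@@H](O[Si](C)(C)C(C)(C)C)C=1O[Li] | intermediate (not isolated)
22 | 3α,9β-bis(TBSO)-11-hydroxy-10βH-eremophilan-8-one | CC(C)(O)[C@H]1C[C@@]2(C)[C@H](CC[C@@H](O[Si](C)(C)C(C)(C)C)[C@@H]2C)[C@@H](O[Si](C)(C)C(C)(C)C)C1=O | intermediate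
23 | C11 chlorosulfite of 22 | CC(C)(OS(=O)Cl)[C@H]1C[C@@]2(C)[C@H](CC[C@@H](O[Si](C)(C)C(C)(C)C)[C@@H]2C)[C@@H](O[Si](C)(C)C(C)(C)C)C1=O | intermediate (not isolated)
24 | 3α,9β-bis(TBSO)-10βH-eremophil-11-en-8-one | C=C(C)[C@H]1C[C@@]2(C)[C@H](CC[C@@H](O[Si](C)(C)C(C)(C)C)[C@@H]2C)[C@@H](O[Si](C)(C)C(C)(C)C)C1=O | intermediate
25 | 3α,9β-dihydroxy-10βH-eremophil-11-en-8-one | C=C(C)[C@H]1C[C@@]2(C)[C@H](CC[C@@H](O)[C@@H]2C)[C@@H](O)C1=O | intermediate
26 | 3-methylbut-2-enoyl chloride | CC(C)=CC(=O)Cl | starting material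
27 | 9β-hydroxy-3α-(3-methylbut-2-enoyloxy)-10βH-eremophil-11-en-8-one | C=C(C)[C@H]1C[C@@]2(C)[C@H](CC[C@@H](OC(=O)C=C(C)C)[C@@H]2C)[C@@H](O)C1=O | intermediate (not isolated)
28 | (3R,4R,5R,7R,9R,10S)-3α,9β-bis(3-methylbut-2-enoyloxy)-10βH-eremophil-11-en-8-one | C=C(C)[C@H]1C[C@@]2(C)[C@H](CC[C@@H](OC(=O)C=C(C)C)[C@@H]2C)[C@@H](OC(=O)C=C(C)C)C1=O | target

**Totals**
Total step count: 16. Longest linear sequence: 16 steps (1 + 2 → 28).

**Three steps most likely to fail**

Step 6 (hydroboration). The diene has two trisubstituted olefins, and borane may also attack the Δ9 bond or be slowed by the dithiolane. The fallback sets out from 6 and returns at 12. The potassium enolate of 6 is hydroxylated with 2-(phenylsulfonyl)-3-phenyloxaziridine at −78 °C, anti to the axial C5 methyl, to give 8,8-ethylenedithio-3α-hydroxy-11,12,13,15-tetranoreremophil-9-en-4-one F1. TBSOTf/2,6-lutidine gives its silyl ether F2. Wittig methylenation (Ph3PCH3Br, KOtBu, toluene, 90 °C) gives the 4-methylene compound F3. Diimide (TsNHNH2, NaOAc, DME–H2O, reflux) reduces only the exocyclic olefin, from the α face, and delivers 12 (4β-CH3).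

Step 9 (cis-selective hydrogenation). Some trans-fused decalone may form. The fallback sets out from 13 and returns at 14. Luche reduction (NaBH4, CeCl3, MeOH, −78 °C) gives 3α-TBSO-11,12,13-trinoreremophil-9-en-8β-ol F4. Hydroxyl-directed hydrogenation with [Ir(cod)(PCy3)(py)]PF6 under H2 in CH2Cl2 delivers hydrogen to C10 from the β face of the coordinating 8β-OH and gives 3α-TBSO-11,12,13-trinor-10βH-eremophilan-8β-ol F5. Dess–Martin oxidation then returns 14.

Step 14 (regioselective dehydration). The conjugated isopropylidene isomer may predominate.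

**Further compounds**
F1 | step 6 | 8,8-ethylenedithio-3α-hydroxy-11,12,13,15-tetranoreremophil-9-en-4-one | C1C[C@@]2(C)C(CC[C@@H](O)C2=O)=CC13SCCS3
F2 | step 6 | 3α-(tert-butyldimethylsilyloxy)-8,8-ethylenedithio-11,12,13,15-tetranoreremophil-9-en-4-one | C1C[C@@]2(C)C(CC[C@@H](O[Si](C)(C)C(C)(C)C)C2=O)=CC13SCCS3
F3 | step 6 | 3α-(tert-butyldimethylsilyloxy)-8,8-ethylenedithio-11,12,13-trinoreremophila-4(15),9-diene | C1C[C@@]2(C)C(CC[C@@H](O[Si](C)(C)C(C)(C)C)C2=C)=CC13SCCS3
F4 | step 9 | 3α-(tert-butyldimethylsilyloxy)-11,12,13-trinoreremophil-9-en-8β-ol | C1C[C@@]2(C)C(CC[C@@H](O[Si](C)(C)C(C)(C)C)[C@@H]2C)=C[C@H]1O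
F5 | step 9 | 3α-(tert-butyldimethylsilyloxy)-11,12,13-trinor-10βH-eremophilan-8β-ol | C1C[C@@]2(C)[C@H](CC[C@@H](O[Si](C)(C)C(C)(C)C)[C@@H]2C)C[C@H]1O
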